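**Retrosynthetic overview**

Numbering (target): C1 = CH(OAc), C2, C3 = C(CH3)(OAc), C4, C5 = ring-fusion CH, C6, C7 = C=O, C8=C9, C10, C11, N12, C13–C15, C16 = quaternary carbon; ring A = C1–C5 + C16, ring B = C5–C8 + C16, ring C = C8–C16 through N12 (nine-membered).
Feature: the C8–C16 bond is common to ring B and ring C, so the atoms C5–C6–C7–C8–C9–C10–C11–N12–C13–C14–C15–C16 form a twelve-membered perimeter, and one transannular bond across it creates rings B and C and the quaternary centre C16 together.
Disconnections: C7 ketone by allylic C–H oxidation; C1 carbinol by ketone reduction; C8–C16 by transannular gold Conia-ene reaction of a C1=C16 silyl enol ether with the ring alkyne C8≡C9; C8≡C9 by ring-closing alkyne metathesis; C5–C6 by cuprate addition with silyl trapping; C15–C16 by B-alkyl Suzuki coupling; ring A by olefin metathesis from (R)-mevalonolactone.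
Ring order: ring A (step 6), twelve-membered cycloalkyne (step 12), rings B and C in one event (step 13).

Key step: step 13

Remark: the carbinol centres of 3, 6, 7 and 25 and the ammonium nitrogen of 19 and 24 are not controlled, since each is later opened, oxidised or deprotonated.

**Route**

Step 1
Reactants: 1 (R)-mevalonolactone
Product: 2 (4R)-4-(tert-butyldimethylsilyloxy)-4-methyltetrahydro-2H-pyran-2-one
Conditions: TBSOTf, 2,6-lutidine, CH2Cl2, 0 °C → rt
Reagents that add atoms: tert-butyldimethylsilyl triflate, CC(C)(C)[Si](C)(C)OS(=O)(=O)C(F)(F)F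
Why: Silylation of a tertiary alcohol with a silyl triflate and a hindered pyridine base should proceed without β-elimination, and the C3 stereocentre of the target is taken unchanged from the chiral pool.

Step 2
Reactants: 2 (4R)-4-(tert-butyldimethylsilyloxy)-4-methyltetrahydro-2H-pyran-2-one
Product: 3 (4R)-4-(tert-butyldimethylsilyloxy)-4-methyltetrahydro-2H-pyran-2-ol (lactol, both anomers)
Conditions: i-Bu2AlH, CH2Cl2, −78 °C; aq potassium sodium tartrate
Reagents that add atoms: none
Why: Partial reduction of a δ-lactone stops at the lactol because the tetrahedral aluminium hemiacetal is stable at low temperature.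

Step 3
Reactants: 3 (4R)-4-(tert-butyldimethylsilyloxy)-4-methyltetrahydro-2H-pyran-2-ol
Product: 4 (3S)-3-(tert-butyldimethylsilyloxy)-3-methylhex-5-en-1-ol
Conditions: Ph3PCH3Br, KOt-Bu, THF, 0 °C → rt
Reagents that add atoms: methyltriphenylphosphonium bromide, C[P+](c1ccccc1)(c1ccccc1)c1ccccc1.[Br-]
Why: Wittig methylenation of the open hydroxy-aldehyde form of the lactol turns the former lactone carbon into the alkene carbon that becomes C5.

Step 4
Reactants: 4 (3S)-3-(tert-butyldimethylsilyloxy)-3-methylhex-5-en-1-ol
Product: 5 (3S)-3-(tert-butyldimethylsilyloxy)-3-methylhex-5-enal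
Conditions: Dess–Martin periodinane, CH2Cl2, rt
Reagents that add atoms: none
Why: Dess–Martin oxidation gives the aldehyde under non-basic conditions that should leave the β-silyloxy group in place.

Step 5
Reactants: 5 (3S)-3-(tert-butyldimethylsilyloxy)-3-methylhex-5-enal
Product: 6 (5S)-5-(tert-butyldimethylsilyloxy)-5-methylocta-1,7-dien-3-ol (both C3 epimers)
Conditions: vinylMgBr, THF, −78 → 0 °C; aq NH4Cl
Reagents that add atoms: vinylmagnesium bromide, C=C[Mg]Br
Why: Grignard 1,2-addition to the aldehyde supplies the future C1 and C16, and the uncontrolled carbinol centre is removed in step 7.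

Step 6
Reactants: 6 (5S)-5-(tert-butyldimethylsilyloxy)-5-methylocta-1,7-dien-3-ol
Product: 7 (5S)-5-(tert-butyldimethylsilyloxy)-5-methylcyclohex-2-en-1-ol (both C1 epimers)
Conditions: second-generation Grubbs catalyst RuCl2(H2IMes)(PCy3)(=CHPh) (3 mol%), CH2Cl2, 40 °C
Reagents that add atoms: none
Why: Ring-closing olefin metathesis of the 1,7-diene closes ring A as a cyclohexene and is driven by loss of ethene.

Step 7
Reactants: 7 (5S)-5-(tert-butyldimethylsilyloxy)-5-methylcyclohex-2-en-1-ol
Product: 8 (5S)-5-(tert-butyldimethylsilyloxy)-5-methylcyclohex-2-en-1-one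
Conditions: MnO2, CH2Cl2, rt
Reagents that add atoms: none
Why: MnO2 oxidation of the secondary allylic alcohol gives the enone under neutral conditions, which avoids elimination of the silyloxy group and aromatisation.

Step 8
Reactants: 8 (5S)-5-(tert-butyldimethylsilyloxy)-5-methylcyclohex-2-en-1-one
Product: 9 (5S)-5-(tert-butyldimethylsilyloxy)-2-iodo-5-methylcyclohex-2-en-1-one
Conditions: I2, pyridine, CH2Cl2, 0 °C → rt
Reagents that add atoms: iodine, [I][I]
Why: Johnson α-iodination of a cyclic enone proceeds by conjugate addition of pyridine, iodination of the enolate and elimination.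

Step 9
Reactants: 10 N-methylallylamine; 11 5-bromopent-2-yne
Product: 12 N-allyl-N-methylpent-3-yn-1-amine
Conditions: K2CO3, MeCN, 50 °C
Reagents that add atoms: none
Why: SN2 N-alkylation of a secondary amine with a primary homopropargylic bromide gives the tertiary amine that carries N12 and both of its chains.

Step 10
Reactants: 9 (5S)-5-(tert-butyldimethylsilyloxy)-2-iodo-5-methylcyclohex-2-en-1-one; 12 N-allyl-N-methylpent-3-yn-1-amine
Product: 14 (5S)-5-(tert-butyldimethylsilyloxy)-5-methyl-2-{3-[methyl(pent-3-yn-1-yl)amino]propyl}cyclohex-2-en-1-one, via B-alkyl-9-BBN adduct 13 (not isolated)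
Conditions: 12, 9-BBN, THF, 0 °C → rt; then 9, PdCl2(dppf) (5 mol%), AsPh3, Cs2CO3, DMF/THF/H2O, rt
Reagents that add atoms: none
Why: 9-BBN hydroborates the terminal alkene much faster than the internal alkyne, and B-alkyl Suzuki–Miyaura coupling of the resulting borane with the 2-iodoenone forms the C15–C16 bond at room temperature.

Step 11
Reactants: 14 (5S)-5-(tert-butyldimethylsilyloxy)-5-methyl-2-{3-[methyl(pent-3-yn-1-yl)amino]propyl}cyclohex-2-en-1-one; 11 5-bromopent-2-yne
Product: 17 open-chain diyne silyl enol ether (pentynyl chain cis to the ring silyloxy group), via pent-3-yn-1-ylmagnesium bromide 15 (not isolated), via bromomagnesium enolate 16 (not isolated)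
Conditions: 11, Mg, THF, rt; then 14, CuBr·SMe2 (20 mol%), TBSCl, HMPA, THF, −78 → −20 °C; Et3N, aq NaHCO3
Reagents that add atoms: tert-butyldimethylsilyl chloride, CC(C)(C)[Si](C)(C)Cl
Why: Copper-catalysed conjugate addition of the Grignard reagent with in situ O-silylation fixes the tetrasubstituted C1=C16 enol ether, and axial attack at C5 on the half-chair that holds the C3 methyl equatorial and the smaller silyloxy group axial should place the chain cis to the C3 oxygen.

Step 12
Reactants: 17 open-chain diyne silyl enol ether
Product: 18 twelve-membered cycloalkyne silyl enol ether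
Conditions: [Mo(≡C–C6H4-4-OMe)(OSiPh3)3] (10 mol%), 5 Å MS, toluene (2 mM), 80 °C
Reagents that add atoms: none
Why: Ring-closing alkyne metathesis of the two methyl-capped alkynes should close the twelve-membered ring because both arms sit on adjacent ring atoms (C5 and C16) and the but-2-yne released is trapped by the molecular sieves.

Step 13
Reactants: 18 twelve-membered cycloalkyne silyl enol ether
Product: 20 tricyclic ketone (C1 ketone; C3 silyl ether; C8=C9 alkene), via ammonium triflimide salt 19 (not isolated)
Conditions: HNTf2 (1.0 equiv), CH2Cl2, 0 °C; then Ph3PAuNTf2 (10 mol%), MeOH (10 equiv), CH2Cl2, 40 °C; aq NaHCO3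
Reagents that add atoms: none
Why: Proposed new method: the cationic monovalent-gold centre binds the ring alkyne C8≡C9 on the outer face of the macrocycle, the enol ether carbon C16 attacks C8 anti to gold from inside the ring, methanol takes the silyl group from the resulting silyloxocarbenium ion, and the proton so released cleaves the C9–Au bond with retention. The closest known reaction type is the monovalent-gold-catalysed 5-exo-dig carbocyclisation of silyl enol ethers onto tethered alkynes (Conia-ene type), which has not been run across a macrocycle. Ring B closes 5-exo-dig through the C5–C6–C7 tether, and ring C is closed in the same event as a transannular contraction of the twelve-membered ring to the nine-membered ring, so no end-to-end medium-ring closure is required. C16 is set cis to the C5–C6 bond because the three-atom tether can only reach the enol ether face that carries C6 (cis-hydrindanone), while anti carboauration and stereoretentive protodeauration put C10 cis to C16, the cis-in-ring alkene of ring C. The step needs 5-exo attack at C8 rather than 6-endo attack at C9, which the short tether, the small Ph3P ligand and the higher strain of the alternative eight-membered ring should favour, and it needs a nitrogen that neither binds gold nor adds to the alkyne, which prior protonation of N12 secures; the tetrasubstituted enol ether leaves no doubt about the nucleophilic carbon.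

Step 14
Reactants: 20 tricyclic ketone
Product: 21 tricyclic C1 alcohol (C1 hydroxyl cis to the C3 silyloxy group)
Conditions: Li, NH3(l), THF, t-BuOH, −78 °C; NH4Cl
Reagents that add atoms: none
Why: Dissolving-metal reduction of the ketone under thermodynamic control should give the equatorial C1 alcohol, cis to the C3 oxygen, because the axial epimer would clash syn-diaxially with the axial C3 methyl group.

Step 15
Reactants: 21 tricyclic C1 alcohol
Product: 22 tricyclic cis-1,3-diol
Conditions: HF·pyridine, THF/pyridine, 0 °C → rt; aq NaHCO3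
Reagents that add atoms: none
Why: Fluoride cleavage of the tertiary silyl ether is placed after the reduction so that no β-hydroxy ketone prone to retro-aldol opening is ever exposed to base.

Step 16
Reactants: 22 tricyclic cis-1,3-diol
Product: 23 tricyclic diacetate
Conditions: Ac2O, Et3N, DMAP, CH2Cl2, rt → 40 °C
Reagents that add atoms: acetic anhydride, CC(=O)OC(C)=O
Why: DMAP-catalysed (Steglich-type) acetylation is forcing enough to esterify the tertiary C3 hydroxyl as well as the secondary C1 hydroxyl.

Step 17
Reactants: 23 tricyclic diacetate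
Product: 25 C7 allylic alcohol of the diacetate (both C7 epimers), via trifluoroacetate salt 24 (not isolated)
Conditions: TFA (1.1 equiv), CH2Cl2, rt, evaporate; then SeO2 (1.5 equiv), 1,4-dioxane, 80 °C; aq NaHCO3
Reagents that add atoms: selenium dioxide, O=[Se]=O
Why: Riley allylic oxidation (ene reaction, then [2,3]-sigmatropic shift) should attack the CH2 on the more substituted alkene terminus C8, which is C7 because C16 bears no hydrogen, while the protonated nitrogen is inert to the oxidant and deactivates C10.

Step 18
Reactants: 25 C7 allylic alcohol of the diacetate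
Product: 26 target, CNP0386920.1
Conditions: MnO2, CH2Cl2, rt
Reagents that add atoms: none
Why: MnO2 oxidises the allylic alcohol selectively to the conjugated C7 ketone and is tolerated by the tertiary amine and both acetates.

**Compound list**

1 | (R)-mevalonolactone, (4R)-4-hydroxy-4-methyltetrahydro-2H-pyran-2-one | C[C@@]1(O)CCOC(=O)C1 | starting material
2 | (4R)-4-(tert-butyldimethylsilyloxy)-4-methyltetrahydro-2H-pyran-2-one | C[C@@]1(O[Si](C)(C)C(C)(C)C)CCOC(=O)C1 | intermediate
3 | (4R)-4-(tert-butyldimethylsilyloxy)-4-methyltetrahydro-2H-pyran-2-ol (lactol, both anomers) | C[C@@]1(O[Si](C)(C)C(C)(C)C)CCOC(O)C1 | intermediate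
4 | (3S)-3-(tert-butyldimethylsilyloxy)-3-methylhex-5-en-1-ol | C[C@@](CC=C)(O[Si](C)(C)C(C)(C)C)CCO | intermediate
5 | (3S)-3-(tert-butyldimethylsilyloxy)-3-methylhex-5-enal | C[C@@](CC=C)(O[Si](C)(C)C(C)(C)C)CC=O | intermediate
6 | (5S)-5-(tert-butyldimethylsilyloxy)-5-methylocta-1,7-dien-3-ol (both C3 epimers) | C[C@@](CC=C)(O[Si](C)(C)C(C)(C)C)CC(O)C=C | intermediate
7 | (5S)-5-(tert-butyldimethylsilyloxy)-5-methylcyclohex-2-en-1-ol (both C1 epimers) | OC1C=CC[C@](C)(O[Si](C)(C)C(C)(C)C)C1 | intermediate
8 | (5S)-5-(tert-butyldimethylsilyloxy)-5-methylcyclohex-2-en-1-one | O=C1C=CC[C@](C)(O[Si](C)(C)C(C)(C)C)C1 | intermediate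
9 | (5S)-5-(tert-butyldimethylsilyloxy)-2-iodo-5-methylcyclohex-2-en-1-one | IC1=CC[C@](C)(O[Si](C)(C)C(C)(C)C)CC1=O | intermediate
10 | N-methylallylamine | C=CCNC | starting material
11 | 5-bromopent-2-yne | CC#CCCBr | starting material
12 | N-allyl-N-methylpent-3-yn-1-amine | C=CCN(C)CCC#CC | intermediate
13 | 9-{3-[methyl(pent-3-yn-1-yl)amino]propyl}-9-borabicyclo[3.3.1]nonane | CC#CCCN(C)CCCB1C2CCCC1CCC2 | intermediate
14 | (5S)-5-(tert-butyldimethylsilyloxy)-5-methyl-2-{3-[methyl(pent-3-yn-1-yl)amino]propyl}cyclohex-2-en-1-one | O=C1C(CCCN(C)CCC#CC)=CC[C@](C)(O[Si](C)(C)C(C)(C)C)C1 | intermediate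
15 | pent-3-yn-1-ylmagnesium bromide | CC#CCC[Mg]Br | intermediate
16 | bromomagnesium enolate of the conjugate adduct (O–Mg on C1, C1=C16, pentynyl chain on C5 cis to the C3 silyloxy group) | CC#CCC[C@@H]1C[C@](C)(O[Si](C)(C)C(C)(C)C)CC(O[Mg]Br)=C1CCCN(C)CCC#CC | intermediate
17 | open-chain diyne silyl enol ether: 1,5-bis(tert-butyldimethylsilyloxy)-5-methylcyclohex-1-ene with the 3-[methyl(pent-3-yn-1-yl)amino]propyl arm on C2 and a pent-3-yn-1-yl chain on C3, chain cis to the C5 silyloxy group and trans to the C5 methyl (cyclohexene numbering) | CC#CCC[C@@H]1C[C@](C)(O[Si](C)(C)C(C)(C)C)CC(O[Si](C)(C)C(C)(C)C)=C1CCCN(C)CCC#CC | intermediate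
18 | twelve-membered cycloalkyne silyl enol ether: the bis-silyl cyclohexene of 17 with C2 and C3 bridged by –(CH2)3–N(CH3)–(CH2)2–C≡C–(CH2)2– (ring alkyne = C8≡C9 of the target) | CC(C)(C)[Si](C)(C)OC1=C2CCCN(C)CCC#CCC[C@@H]2C[C@](C)(O[Si](C)(C)C(C)(C)C)C1 | intermediate
19 | N12-protonated 18 as its bis(trifluoromethanesulfonyl)imide salt | CC(C)(C)[Si](C)(C)OC1=C2CCC[NH+](C)CCC#CCC[C@@H]2C[C@](C)(O[Si](C)(C)C(C)(C)C)C1.O=S(=O)([N-]S(=O)(=O)C(F)(F)F)C(F)(F)F | intermediate
20 | tricyclic ketone: target skeleton with C1 ketone, C3 tert-butyldimethylsilyl ether, C7 CH2 and C8=C9 (C10 cis to C16); C3–O, C5–C6 and C16–C8 on one face of ring A | O=C1C[C@@](C)(O[Si](C)(C)C(C)(C)C)C[C@H]2CC/C3=C/CCN(C)CCC[C@@]321 | intermediate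
21 | tricyclic C1 alcohol: as 20 with C1 hydroxyl on the same face as the C3 silyloxy group | O[C@H]1C[C@@](C)(O[Si](C)(C)C(C)(C)C)C[C@H]2CC/C3=C/CCN(C)CCC[C@@]321 | intermediate
22 | tricyclic cis-1,3-diol (C1 and C3 hydroxyls on one face) | O[C@H]1C[C@@](C)(O)C[C@H]2CC/C3=C/CCN(C)CCC[C@@]321 | intermediate
23 | tricyclic diacetate (target lacking the C7 carbonyl) | CC(=O)O[C@H]1C[C@@](C)(OC(C)=O)C[C@H]2CC/C3=C/CCN(C)CCC[C@@]321 | intermediate
24 | N12-protonated 23 as its trifluoroacetate salt | CC(=O)O[C@H]1C[C@@](C)(OC(C)=O)C[C@H]2CC/C3=C/CC[NH+](C)CCC[C@@]321.[O-]C(=O)C(F)(F)F | intermediate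
25 | C7 allylic alcohol of the diacetate (both C7 epimers) | CC(=O)O[C@H]1C[C@@](C)(OC(C)=O)C[C@H]2CC(O)/C3=C/CCN(C)CCC[C@@]321 | intermediate
26 | CNP0386920.1: (1S,3S,5S,16S) in the numbering above, C8=C9 with C10 cis to C16 | CC(=O)O[C@H]1C[C@@](C)(OC(C)=O)C[C@H]2CC(=O)/C3=C/CCN(C)CCC[C@@]321 | target

**Step count**

Total: 18 steps. Longest linear sequence: 17 steps (steps 1–8 and 10–18 from 1); step 9 is a one-step branch.

**Steps most likely to fail**

Step 13 (proposed new method). The catalyst may be sequestered if the nitrogen is under-protonated, the enol ether may be lost to the acid before the C–C bond forms, or the macrocycle may hold C16 away from C8 so that 6-endo attack at C9 or no cyclisation results. The fallback uses known chemistry only, leaves the route at 9 and returns at 20: ring B is closed by the ordinary open-chain gold cyclisation and ring C afterwards by N-alkylation. N-Methylallylamine 10 is converted with Boc2O into tert-butyl allyl(methyl)carbamate F1, hydroboration with 9-BBN gives tert-butyl [3-(9-borabicyclo[3.3.1]nonan-9-yl)propyl](methyl)carbamate F2, and coupling with 9 under the conditions of step 10 gives the carbamate enone F3. 4-Chlorobut-1-yne is lithiated (n-BuLi) and opened onto oxirane (BF3·OEt2) to give 6-chlorohex-3-yn-1-ol F4, Appel bromination (CBr4, PPh3) gives 1-bromo-6-chlorohex-3-yne F5, and magnesium inserts at the carbon–bromine bond to give (6-chlorohex-3-yn-1-yl)magnesium bromide F6. Copper-catalysed addition of F6 to F3 with TBSCl/HMPA as in step 11 gives, through the bromomagnesium enolate F7, the open-chain chloro silyl enol ether F8. Ph3PAuNTf2 in CH2Cl2/MeOH should then close ring B by the established 5-exo-dig carbocyclisation to the cis-hydrindanone carbamate F9, whose 3-chloropropylidene chain has C10 cis to C16. TFA removes the Boc group to give the secondary amine chloride F10, and K2CO3 with NaI in MeCN at high dilution closes the nine-membered ring by intramolecular N-alkylation to give 20.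

Step 12. Intermolecular metathesis (oligomerisation) may outpace ring closure at the lower size limit of cycloalkynes, or the amine may slow catalyst turnover. The fallback leaves the route at 9 and returns at 18: the macrocycle is closed at the N12–C11 bond instead of at the alkyne. The first fallback is followed from 9 to the open-chain chloro silyl enol ether F8. TMSOTf/2,6-lutidine in CH2Cl2 followed by methanol removes the Boc group without touching either silyl group and gives the amino chloride silyl enol ether F11. K2CO3 and NaI in MeCN at high dilution (70 °C) then form the twelve-membered ring by N-alkylation to give 18.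

Step 14. Kinetic protonation from the more open face may give the axial C1 alcohol, or enolisation may leave the reduction incomplete. The fallback leaves the route at 20 and returns at 22: deprotection and reduction are inverted so that the free C3 hydroxyl steers the hydride. HF·pyridine converts 20 into the β-hydroxy ketone F12. Et2BOMe and then NaBH4 in THF/MeOH at −78 °C (boron chelate between the C3 oxygen and the C1 carbonyl, external hydride from the opposite face, 1,3-syn reduction of the Narasaka–Prasad type) should give the cis-1,3-diol 22 after methanolic work-up.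

**Further compounds**

F1 | step 13 | tert-butyl allyl(methyl)carbamate | C=CCN(C)C(=O)OC(C)(C)C
F2 | step 13 | tert-butyl [3-(9-borabicyclo[3.3.1]nonan-9-yl)propyl](methyl)carbamate | CN(CCCB1C2CCCC1CCC2)C(=O)OC(C)(C)C
F3 | step 13 | carbamate enone, tert-butyl {3-[(4S)-4-(tert-butyldimethylsilyloxy)-4-methyl-6-oxocyclohex-1-en-1-yl]propyl}(methyl)carbamate | O=C1C(CCCN(C)C(=O)OC(C)(C)C)=CC[C@](C)(O[Si](C)(C)C(C)(C)C)C1
F4 | step 13 | 6-chlorohex-3-yn-1-ol | OCCC#CCCCl
F5 | step 13 | 1-bromo-6-chlorohex-3-yne | BrCCC#CCCCl
F6 | step 13 | (6-chlorohex-3-yn-1-yl)magnesium bromide | ClCCC#CCC[Mg]Br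
F7 | step 13 | bromomagnesium enolate of the carbamate conjugate adduct | ClCCC#CCC[C@@H]1C[C@](C)(O[Si](C)(C)C(C)(C)C)CC(O[Mg]Br)=C1CCCN(C)C(=O)OC(C)(C)C
F8 | step 13 | open-chain chloro silyl enol ether (6-chlorohex-3-ynyl chain cis to the ring silyloxy group, N-Boc arm) | ClCCC#CCC[C@@H]1C[C@](C)(O[Si](C)(C)C(C)(C)C)CC(O[Si](C)(C)C(C)(C)C)=C1CCCN(C)C(=O)OC(C)(C)C
F9 | step 13 | cis-hydrindanone carbamate with 3-chloropropylidene chain on C8 (C10 cis to C16) | O=C1C[C@@](C)(O[Si](C)(C)C(C)(C)C)C[C@H]2CC/C(=C/CCCl)[C@]21CCCN(C)C(=O)OC(C)(C)C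
F10 | step 13 | secondary amine chloride (F9 without the Boc group) | O=C1C[C@@](C)(O[Si](C)(C)C(C)(C)C)C[C@H]2CC/C(=C/CCCl)[C@]21CCCNC
F11 | step 12 | amino chloride silyl enol ether (F8 without the Boc group) | ClCCC#CCC[C@@H]1C[C@](C)(O[Si](C)(C)C(C)(C)C)CC(O[Si](C)(C)C(C)(C)C)=C1CCCNC
F12 | step 14 | tricyclic β-hydroxy ketone (20 without the silyl group) | O=C1C[C@@](C)(O)C[C@H]2CC/C3=C/CCN(C)CCC[C@@]321
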